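**Retrosynthetic overview** (unprimed locants and rings A/C = the 2S chroman half; primed locants and rings B/D = the 2'R half; A, B are the arenes, C, D the pyran rings)
1. The target comes from a bis-pivalate diethyl ester by one global saponification; ring D (O1', C2', C3', C4', C4a', C8a') is the last ring closed.
2. Ring D is closed by a catalyst-controlled oxa-[4+2] cycloaddition of an ortho-quinone methide on ring B with the methylidene end of a C14 triene ester. It forms C4'–C3' and O1'–C2', sets C2' (R) and brings in the whole second side chain. The enabling feature is that phenolic O1' on C8a' and benzylic C4' on the adjacent C4a' form a latent 1-oxadiene (O1'=C8a'–C4a'=C4'), while C3'/C2' map onto a 1,1-disubstituted alkene whose substituted carbon takes the oxygen.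
3. The biaryl bond C5–C5' comes from a Suzuki–Miyaura coupling of the (2S)-chroman 5-boronate with a 2-bromosalicylaldehyde (ring B), whose formyl carbon is the masked C4'.
4. Ring C is made by the same cycloaddition on the monomeric bromo salicyl alcohol with the enantiomeric catalyst. Both arenes derive from one bromosalicylaldehyde (from 1-bromo-2,5-dimethoxy-4-methylbenzene); the triene ester comes from a Grignard addition, a Johnson–Claisen rearrangement and a Still–Gennari olefination.
5. Order of events: rings A and B are purchased arenes, then ring C (step 9), the biaryl bond (step 11) and ring D (step 13).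

Key step: step 13

Assumption: the target notation leaves the C5–C5' axis undefined; because the two halves are constitutionally identical and of opposite configuration (2S, 2'R), the two axial forms are mirror images, so the route sets only the two carbon stereocentres and carries the biaryl intermediates as mixtures of atropisomers.

Step 1
Reactants: 1 4-bromo-2-methylbut-1-ene; 2 2-methylprop-2-enal (methacrolein)
Product: 4 2,6-dimethylhepta-1,6-dien-3-ol (racemic), via 3-methylbut-3-enylmagnesium bromide 3 (not isolated)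
Conditions: Mg, THF, 40 °C; then 2, −40 to 0 °C; H2O/NH4Cl work-up
Reagents that add atoms: none
Why: Grignard 1,2-addition of a homoallyl magnesium reagent to an enal is reliable; the carbinol centre is left racemic on purpose because it is destroyed in step 2.

Step 2
Reactants: 4 2,6-dimethylhepta-1,6-dien-3-ol; 5 triethyl orthoacetate
Product: 7 ethyl (4E)-4,8-dimethylnona-4,8-dienoate, via mixed ketene acetal 6 (not isolated)
Conditions: 5 (5 equiv), EtCO2H (cat.), 140 °C, EtOH distilled off
Reagents that add atoms: none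
Why: Johnson–Claisen rearrangement: the [3,3]-shift of ketene acetal 6 through a chair transition state with the homoallyl group equatorial should set the 4E trisubstituted alkene and add two carbons.

Step 3
Reactants: 7 ethyl (4E)-4,8-dimethylnona-4,8-dienoate
Product: 8 (4E)-4,8-dimethylnona-4,8-dienal
Conditions: iBu2AlH (1.05 equiv), CH2Cl2, −78 °C; aq. KNaC4H4O6
Reagents that add atoms: none
Why: Partial ester reduction with iBu2AlH at −78 °C stops at the aluminium hemiacetal, which releases the aldehyde on work-up; the isolated alkenes are inert.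

Step 4
Reactants: 8 (4E)-4,8-dimethylnona-4,8-dienal; 9 ethyl 2-[bis(2,2,2-trifluoroethoxy)phosphoryl]propanoate
Product: 10 ethyl (2Z,6E)-2,6,10-trimethylundeca-2,6,10-trienoate
Conditions: 9, KN(SiMe3)2, 18-crown-6, THF, −78 °C; then 8
Reagents that add atoms: none
Why: Still–Gennari olefination: the bis(trifluoroethyl) phosphonate eliminates fast from the kinetic adduct, which should give the 2Z trisubstituted enoate that the target requires.

Step 5
Reactants: 11 1-bromo-2,5-dimethoxy-4-methylbenzene
Product: 13 2-bromo-3,6-dimethoxy-5-methylbenzaldehyde, via ortho-lithiated arene 12 (not isolated)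
Conditions: LiN(iPr)2, THF, −78 °C; DMF, −78 to 0 °C; H2O
Reagents that add atoms: N,N-dimethylformamide, CN(C)C=O
Why: Directed ortho-lithiation takes the only ring proton flanked by bromine and methoxy (the most acidic site), −78 °C suppresses aryne formation, and DMF formylates the aryllithium.

Step 6
Reactants: 13 2-bromo-3,6-dimethoxy-5-methylbenzaldehyde
Product: 14 2-bromo-3,6-dihydroxy-5-methylbenzaldehyde
Conditions: BBr3 (4 equiv), CH2Cl2, −78 °C to rt; H2O
Reagents that add atoms: none
Why: Lewis-acid ether cleavage with BBr3 removes both methyl ethers at a stage where no alkene is present, the ether ortho to the formyl group reacting first through chelation.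

Step 7
Reactants: 14 2-bromo-3,6-dihydroxy-5-methylbenzaldehyde
Product: 15 2-bromo-3-formyl-4-hydroxy-5-methylphenyl 2,2-dimethylpropanoate
Conditions: PivCl (1.05 equiv), Et3N, CH2Cl2, −20 to 0 °C
Reagents that add atoms: pivaloyl chloride, CC(C)(C)C(=O)Cl
Why: Selective O-acylation: the 6-OH is held in a hydrogen bond to the formyl group and flanked by methyl, so the 3-OH should be pivaloylated alone; the pivalate later keeps this oxygen from acting as a nucleophile.

Step 8
Reactants: 15 2-bromo-3-formyl-4-hydroxy-5-methylphenyl 2,2-dimethylpropanoate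
Product: 16 2-bromo-4-hydroxy-3-(hydroxymethyl)-5-methylphenyl 2,2-dimethylpropanoate
Conditions: NaBH4, THF/MeOH, 0 °C
Reagents that add atoms: none
Why: Chemoselective NaBH4 reduction of the aryl aldehyde gives the ortho-hydroxybenzyl alcohol; the hindered aryl pivalate is stable at 0 °C.

Step 9
Reactants: 16 2-bromo-4-hydroxy-3-(hydroxymethyl)-5-methylphenyl 2,2-dimethylpropanoate; 10 ethyl (2Z,6E)-2,6,10-trimethylundeca-2,6,10-trienoate
Product: 18 ethyl (2Z,6E)-9-[(2S)-5-bromo-6-(2,2-dimethylpropanoyloxy)-2,8-dimethyl-3,4-dihydro-2H-chromen-2-yl]-2,6-dimethylnona-2,6-dienoate, via ortho-quinone methide 17 (not isolated)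
Conditions: N-triflyl phosphoramide of 3,3'-bis(2,4,6-triisopropylphenyl)-1,1'-bi-2-naphthol (C51H57F3NO5PS, 10 mol %, enantiomer giving the 2S product), 10 (2 equiv), 5 Å molecular sieves, toluene, 40 °C
Reagents that add atoms: none
Why: Proposed new method: the chiral acid ionises the ortho-hydroxybenzyl alcohol to ortho-quinone methide 17 inside a hydrogen-bonded ion pair, the methylidene carbon of 10 attacks the exocyclic CH2 and the phenolic oxygen closes on the developing tertiary cation at C2 within the chiral pocket (asynchronous inverse-electron-demand oxa-[4+2] cycloaddition), so the catalyst should decide which alkene face is used, with the sense to be calibrated on a model; the closest known reactions are the thermal racemic cycloaddition of ortho-quinone methides with 1,1-disubstituted alkenes and the chiral phosphoric-acid-type [4+2] cycloadditions of ortho-quinone methides with styrenes and enol ethers.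

Step 10
Reactants: 18 ethyl (2Z,6E)-9-[(2S)-5-bromo-6-(2,2-dimethylpropanoyloxy)-2,8-dimethyl-3,4-dihydro-2H-chromen-2-yl]-2,6-dimethylnona-2,6-dienoate
Product: 19 ethyl (2Z,6E)-9-[(2S)-6-(2,2-dimethylpropanoyloxy)-2,8-dimethyl-5-(4,4,5,5-tetramethyl-1,3,2-dioxaborolan-2-yl)-3,4-dihydro-2H-chromen-2-yl]-2,6-dimethylnona-2,6-dienoate
Conditions: B2pin2, Pd(OAc)2 (5 mol %), SPhos (2-dicyclohexylphosphino-2',6'-dimethoxybiphenyl), KOAc, 1,4-dioxane, 90 °C
Reagents that add atoms: bis(pinacolato)diboron, CC1(C)OB(OC1(C)C)B1OC(C)(C)C(C)(C)O1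
Why: Miyaura borylation: zerovalent palladium inserts into the hindered C5–Br bond and acetate-assisted transmetalation with B2pin2 gives the pinacol boronate; esters, pivalate and alkenes tolerate KOAc.

Step 11
Reactants: 19 ethyl (2Z,6E)-9-[(2S)-6-(2,2-dimethylpropanoyloxy)-2,8-dimethyl-5-(4,4,5,5-tetramethyl-1,3,2-dioxaborolan-2-yl)-3,4-dihydro-2H-chromen-2-yl]-2,6-dimethylnona-2,6-dienoate; 15 2-bromo-3-formyl-4-hydroxy-5-methylphenyl 2,2-dimethylpropanoate
Product: 20 ethyl (2Z,6E)-9-[(2S)-5-[6-(2,2-dimethylpropanoyloxy)-2-formyl-3-hydroxy-4-methylphenyl]-6-(2,2-dimethylpropanoyloxy)-2,8-dimethyl-3,4-dihydro-2H-chromen-2-yl]-2,6-dimethylnona-2,6-dienoate (two atropisomers)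
Conditions: Pd(OAc)2 (5 mol %), SPhos (10 mol %), K3PO4, toluene/H2O 10:1, 90 °C
Reagents that add atoms: none
Why: Suzuki–Miyaura coupling: the ortho-formyl group activates the C–Br bond of 15 for oxidative addition and the bulky electron-rich phosphine SPhos is the established ligand for tetra-ortho-substituted biaryls; the new axis forms without control and both atropisomers are taken on.

Step 12
Reactants: 20 ethyl (2Z,6E)-9-[(2S)-5-[6-(2,2-dimethylpropanoyloxy)-2-formyl-3-hydroxy-4-methylphenyl]-6-(2,2-dimethylpropanoyloxy)-2,8-dimethyl-3,4-dihydro-2H-chromen-2-yl]-2,6-dimethylnona-2,6-dienoate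
Product: 21 ethyl (2Z,6E)-9-[(2S)-5-[6-(2,2-dimethylpropanoyloxy)-3-hydroxy-2-(hydroxymethyl)-4-methylphenyl]-6-(2,2-dimethylpropanoyloxy)-2,8-dimethyl-3,4-dihydro-2H-chromen-2-yl]-2,6-dimethylnona-2,6-dienoate (two atropisomers)
Conditions: NaBH4, THF/EtOH, 0 °C
Reagents that add atoms: none
Why: Chemoselective NaBH4 reduction of the aryl aldehyde unveils the ortho-hydroxybenzyl alcohol of ring B; enoates and aryl pivalates are untouched at 0 °C.

Step 13
Reactants: 21 ethyl (2Z,6E)-9-[(2S)-5-[6-(2,2-dimethylpropanoyloxy)-3-hydroxy-2-(hydroxymethyl)-4-methylphenyl]-6-(2,2-dimethylpropanoyloxy)-2,8-dimethyl-3,4-dihydro-2H-chromen-2-yl]-2,6-dimethylnona-2,6-dienoate; 10 ethyl (2Z,6E)-2,6,10-trimethylundeca-2,6,10-trienoate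
Product: 23 diethyl (2Z,2'Z,6E,6'E)-9,9'-[(2S,2'R)-6,6'-bis(2,2-dimethylpropanoyloxy)-2,2',8,8'-tetramethyl-3,3',4,4'-tetrahydro-2H,2'H-[5,5'-bichromene]-2,2'-diyl]bis(2,6-dimethylnona-2,6-dienoate), via ring-B ortho-quinone methide 22 (not isolated)
Conditions: N-triflyl phosphoramide of 3,3'-bis(2,4,6-triisopropylphenyl)-1,1'-bi-2-naphthol (C51H57F3NO5PS, 10 mol %, enantiomer giving the 2'R product), 10 (3 equiv), 5 Å molecular sieves, toluene, 40 °C
Reagents that add atoms: none
Why: Proposed new method: the chiral acid ionises the ortho-hydroxybenzyl alcohol of ring B to ortho-quinone methide 22, held as a hydrogen-bonded ion pair, and the methylidene terminus of 10 adds in an asynchronous inverse-electron-demand oxa-[4+2] cycloaddition in which the C4'–C3' bond leads, C2' acquires tertiary cationic character and O1' then closes on it inside the chiral pocket. The closest known reactions are the thermal racemic cycloaddition of ortho-quinone methides with 1,1-disubstituted alkenes to 2,2-disubstituted chromans, the chiral Brønsted-acid-catalysed [4+2] cycloadditions of ortho-quinone methides with styrenes and enol ethers, and confined-acid asymmetric hydroalkoxylation of 1,1-dialkylethenes, where methyl is told from a CH2R group at a forming tertiary C–O bond; new here is enantiocontrol with an unactivated dialkylethene. Ring D is closed by an intermolecular [4+2] cycloaddition that forms both of its new sigma bonds (C4'–C3' and O1'–C2') in one operation. C2' is set by the catalyst (the acid that furnishes 2'R should be the antipode of the acid used in step 9, with the sense to be calibrated on a model), not by the remote 2S centre. The step needs oxygen to go to the more substituted alkene carbon (secured by the tertiary cation character), reaction at the terminal methylidene and not at the trisubstituted or ester-bearing alkenes (sterics and electron demand), and ionisation on ring B only, which is secured because O1'H is the only free phenol: O6 of ring A is pivaloylated, which also blocks closure of a 6H-benzo[c]chromene onto C4'. Both atropisomers of 21 should converge on 23, which is expected as the pair of axial antipodes.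

Step 14
Reactants: 23 diethyl (2Z,2'Z,6E,6'E)-9,9'-[(2S,2'R)-6,6'-bis(2,2-dimethylpropanoyloxy)-2,2',8,8'-tetramethyl-3,3',4,4'-tetrahydro-2H,2'H-[5,5'-bichromene]-2,2'-diyl]bis(2,6-dimethylnona-2,6-dienoate)
Product: 24 (2Z,2'Z,6E,6'E)-9,9'-[(2S,2'R)-6,6'-dihydroxy-2,2',8,8'-tetramethyl-3,3',4,4'-tetrahydro-2H,2'H-[5,5'-bichromene]-2,2'-diyl]bis(2,6-dimethylnona-2,6-dienoic acid) (CNP0282703.1)
Conditions: LiOH (12 equiv), THF/MeOH/H2O, 40 °C, argon; then 1 M HCl to pH 3
Reagents that add atoms: lithium hydroxide, [Li+].[OH-] (its oxygen ends in each CO2H group)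
Why: Saponification cleaves the two aryl pivalates and the two ethyl esters in one operation; there is no stereocentre alpha to a carbonyl, the ether-linked quaternary centres are inert to base, and exclusion of air protects the 6-hydroxychroman units.

**Compound list**
1 | 4-bromo-2-methylbut-1-ene | C=C(C)CCBr | starting material
2 | 2-methylprop-2-enal (methacrolein) | C=C(C)C=O | starting material
3 | 3-methylbut-3-enylmagnesium bromide | C=C(C)CC[Mg]Br | intermediate (not isolated)
4 | 2,6-dimethylhepta-1,6-dien-3-ol (racemic) | C=C(C)CCC(O)C(C)=C | intermediate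
5 | triethyl orthoacetate | CC(OCC)(OCC)OCC | starting material
6 | 3-[(1-ethoxyethenyl)oxy]-2,6-dimethylhepta-1,6-diene (mixed ketene acetal) | C=C(OCC)OC(CCC(C)=C)C(C)=C | intermediate (not isolated)
7 | ethyl (4E)-4,8-dimethylnona-4,8-dienoate | CCOC(=O)CC/C(C)=C/CCC(C)=C | intermediate
8 | (4E)-4,8-dimethylnona-4,8-dienal | O=CCC/C(C)=C/CCC(C)=C | intermediate
9 | ethyl 2-[bis(2,2,2-trifluoroethoxy)phosphoryl]propanoate | CCOC(=O)C(C)P(=O)(OCC(F)(F)F)OCC(F)(F)F | starting material
10 | ethyl (2Z,6E)-2,6,10-trimethylundeca-2,6,10-trienoate | C=C(C)CC/C=C(\C)CC/C=C(/C)C(=O)OCC | intermediate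
11 | 1-bromo-2,5-dimethoxy-4-methylbenzene | COc1cc(C)c(OC)cc1Br | starting material
12 | (2-bromo-3,6-dimethoxy-5-methylphenyl)lithium | COc1cc(C)c(OC)c([Li])c1Br | intermediate (not isolated)
13 | 2-bromo-3,6-dimethoxy-5-methylbenzaldehyde | COc1cc(C)c(OC)c(C=O)c1Br | intermediate
14 | 2-bromo-3,6-dihydroxy-5-methylbenzaldehyde | Oc1cc(C)c(O)c(C=O)c1Br | intermediate
15 | 2-bromo-3-formyl-4-hydroxy-5-methylphenyl 2,2-dimethylpropanoate | CC(C)(C)C(=O)Oc1cc(C)c(O)c(C=O)c1Br | intermediate
16 | 2-bromo-4-hydroxy-3-(hydroxymethyl)-5-methylphenyl 2,2-dimethylpropanoate | CC(C)(C)C(=O)Oc1cc(C)c(O)c(CO)c1Br | intermediate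
17 | 2-bromo-5-methyl-3-methylidene-4-oxocyclohexa-1,5-dien-1-yl 2,2-dimethylpropanoate (ortho-quinone methide) | C=C1C(=O)C(C)=CC(OC(=O)C(C)(C)C)=C1Br | intermediate (not isolated)
18 | ethyl (2Z,6E)-9-[(2S)-5-bromo-6-(2,2-dimethylpropanoyloxy)-2,8-dimethyl-3,4-dihydro-2H-chromen-2-yl]-2,6-dimethylnona-2,6-dienoate | C/C(=C/CC/C(C)=C/CC[C@@]1(C)CCc2c(c(C)cc(OC(=O)C(C)(C)C)c2Br)O1)C(=O)OCC | intermediate
19 | ethyl (2Z,6E)-9-[(2S)-6-(2,2-dimethylpropanoyloxy)-2,8-dimethyl-5-(4,4,5,5-tetramethyl-1,3,2-dioxaborolan-2-yl)-3,4-dihydro-2H-chromen-2-yl]-2,6-dimethylnona-2,6-dienoate | C/C(=C/CC/C(C)=C/CC[C@@]1(C)CCc2c(c(C)cc(OC(=O)C(C)(C)C)c2B3OC(C)(C)C(C)(C)O3)O1)C(=O)OCC | intermediate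
20 | ethyl (2Z,6E)-9-[(2S)-5-[6-(2,2-dimethylpropanoyloxy)-2-formyl-3-hydroxy-4-methylphenyl]-6-(2,2-dimethylpropanoyloxy)-2,8-dimethyl-3,4-dihydro-2H-chromen-2-yl]-2,6-dimethylnona-2,6-dienoate (axis undefined) | C/C(=C/CC/C(C)=C/CC[C@@]1(C)CCc2c(c(C)cc(OC(=O)C(C)(C)C)c2-c2c(OC(=O)C(C)(C)C)cc(C)c(O)c2C=O)O1)C(=O)OCC | intermediate
21 | ethyl (2Z,6E)-9-[(2S)-5-[6-(2,2-dimethylpropanoyloxy)-3-hydroxy-2-(hydroxymethyl)-4-methylphenyl]-6-(2,2-dimethylpropanoyloxy)-2,8-dimethyl-3,4-dihydro-2H-chromen-2-yl]-2,6-dimethylnona-2,6-dienoate (axis undefined) | C/C(=C/CC/C(C)=C/CC[C@@]1(C)CCc2c(c(C)cc(OC(=O)C(C)(C)C)c2-c2c(OC(=O)C(C)(C)C)cc(C)c(O)c2CO)O1)C(=O)OCC | intermediate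
22 | ethyl (2Z,6E)-9-[(2S)-5-[2-(2,2-dimethylpropanoyloxy)-4-methyl-6-methylidene-5-oxocyclohexa-1,3-dien-1-yl]-6-(2,2-dimethylpropanoyloxy)-2,8-dimethyl-3,4-dihydro-2H-chromen-2-yl]-2,6-dimethylnona-2,6-dienoate (ring-B ortho-quinone methide) | C/C(=C/CC/C(C)=C/CC[C@@]1(C)CCc2c(c(C)cc(OC(=O)C(C)(C)C)c2C3=C(OC(=O)C(C)(C)C)C=C(C)C(=O)C3=C)O1)C(=O)OCC | intermediate (not isolated)
23 | diethyl (2Z,2'Z,6E,6'E)-9,9'-[(2S,2'R)-6,6'-bis(2,2-dimethylpropanoyloxy)-2,2',8,8'-tetramethyl-3,3',4,4'-tetrahydro-2H,2'H-[5,5'-bichromene]-2,2'-diyl]bis(2,6-dimethylnona-2,6-dienoate) | C/C(=C/CC/C(C)=C/CC[C@@]1(C)CCc2c(c(C)cc(OC(=O)C(C)(C)C)c2-c2c(OC(=O)C(C)(C)C)cc(C)c3c2CC[C@@](C)(CC/C=C(\C)CC/C=C(/C)C(=O)OCC)O3)O1)C(=O)OCC | intermediate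
24 | (2Z,2'Z,6E,6'E)-9,9'-[(2S,2'R)-6,6'-dihydroxy-2,2',8,8'-tetramethyl-3,3',4,4'-tetrahydro-2H,2'H-[5,5'-bichromene]-2,2'-diyl]bis(2,6-dimethylnona-2,6-dienoic acid) | C/C(=C/CC/C(C)=C/CC[C@@]1(C)CCc2c(c(C)cc(O)c2-c2c(O)cc(C)c3c2CC[C@@](C)(CC/C=C(\C)CC/C=C(/C)C(=O)O)O3)O1)C(=O)O | target

**Step count and risks**
Total step count: 14. Longest linear sequence: 10 steps (11 → 13 → 14 → 15 → 16 → 18 → 19 → 20 → 21 → 23 → 24); the triene ester 10 (4 steps) enters at steps 9 and 13.

Steps most likely to fail:

1. Step 9 (Proposed new method). The chiral anion may fail to tell methyl from the CH2 chain at the forming C2–O bond, giving low enantioselectivity. The acid may also isomerise the methylidene group or trigger cation–olefin cyclisation, and the quinone methide may oligomerise faster than it is trapped. The fallback sets out from 16 and 10 and comes back at 18. Heating 16 with 10 (3 equiv) in toluene at 150 °C in a sealed vessel, without catalyst, should give the racemic bromochroman ester F1; this thermal dehydration to the ortho-quinone methide and its cycloaddition to a 1,1-disubstituted alkene is a known reaction type. Preparative chromatography on a chiral stationary phase (amylose tris(3,5-dimethylphenylcarbamate), supercritical CO2/alcohol) then delivers the (2S)-enantiomer, which is 18.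

2. Step 13 (Proposed new method). In addition to the points above, the stereogenic axis next to C4' makes the two atropisomers of 21 diastereomeric substrates for the chiral acid, so one may react slowly or with poor facial selectivity at C2'. Ionisation next to the hindered biaryl may also be slow. The fallback sets out from 16, 10 and 19 and comes back at 23; it closes ring D on the monomer and makes the biaryl bond last, with known chemistry only. The thermal cycloaddition of 16 and 10 described above gives racemate F1, and the second fraction of the same resolution is the (2R)-bromochroman ester F2. Coupling F2 with boronate 19 under the conditions of step 11 (Pd(OAc)2, SPhos, K3PO4, toluene/H2O, 90 °C) should give 23 directly, so both enantiomers from the resolution are used.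

3. Step 11. Transmetalation at the doubly ortho-substituted boronate may be slow, so that protodeboronation consumes the advanced fragment 19. The salicylaldehyde phenoxide may bind palladium, and aqueous base may partly cleave the pivalates. The fallback sets out from 16 and 18 and comes back at 21; it puts boron on the cheap arene and masks ring B. Treating 16 with 2,2-dimethoxypropane and catalytic TsOH in acetone should give the acetonide F3. Miyaura borylation (B2pin2, Pd(OAc)2, SPhos, KOAc, dioxane, 90 °C) converts it into the boronate F4, which is used in excess in a Suzuki–Miyaura coupling with bromide 18 to give the biaryl acetonide F5. Mild hydrolysis (AcOH/H2O/THF, 40 °C) then releases 21; steps 10 and 12 are not needed on this path.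

**Further compounds**
F1 | step 9 | ethyl (2Z,6E)-9-[5-bromo-6-(2,2-dimethylpropanoyloxy)-2,8-dimethyl-3,4-dihydro-2H-chromen-2-yl]-2,6-dimethylnona-2,6-dienoate (racemic) | C/C(=C/CC/C(C)=C/CCC1(C)CCc2c(c(C)cc(OC(=O)C(C)(C)C)c2Br)O1)C(=O)OCC
F2 | step 13 | ethyl (2Z,6E)-9-[(2R)-5-bromo-6-(2,2-dimethylpropanoyloxy)-2,8-dimethyl-3,4-dihydro-2H-chromen-2-yl]-2,6-dimethylnona-2,6-dienoate | C/C(=C/CC/C(C)=C/CC[C@]1(C)CCc2c(c(C)cc(OC(=O)C(C)(C)C)c2Br)O1)C(=O)OCC
F3 | step 11 | 5-bromo-2,2,8-trimethyl-4H-1,3-benzodioxin-6-yl 2,2-dimethylpropanoate | CC1(C)OCc2c(O1)c(C)cc(OC(=O)C(C)(C)C)c2Br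
F4 | step 11 | 2,2,8-trimethyl-5-(4,4,5,5-tetramethyl-1,3,2-dioxaborolan-2-yl)-4H-1,3-benzodioxin-6-yl 2,2-dimethylpropanoate | CC1(C)OCc2c(O1)c(C)cc(OC(=O)C(C)(C)C)c2B3OC(C)(C)C(C)(C)O3
F5 | step 11 | ethyl (2Z,6E)-9-[(2S)-6-(2,2-dimethylpropanoyloxy)-5-[6-(2,2-dimethylpropanoyloxy)-2,2,8-trimethyl-4H-1,3-benzodioxin-5-yl]-2,8-dimethyl-3,4-dihydro-2H-chromen-2-yl]-2,6-dimethylnona-2,6-dienoate (axis undefined) | C/C(=C/CC/C(C)=C/CC[C@@]1(C)CCc2c(c(C)cc(OC(=O)C(C)(C)C)c2-c2c(OC(=O)C(C)(C)C)cc(C)c3c2COC(C)(C)O3)O1)C(=O)OCC
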